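I left the flask stirring. Its charge, the earlier birch run and the readings wanted stood as follows.

- birch: starting material 1.5 M; reagent 1.1 M; free catalyst 12 mM; second catalyst 7.5 mM; run made earlier
- flask: starting material 1.5 M; reagent 2.25 M; free catalyst 12 mM; second catalyst 7.5 mM; time 10 h

birch run (percent of the starting material charged)

| time / h | isomer of the product / % | target / % |
|---|---|---|
| 1.00 | 43 | 15 |
| 3.00 | 68 | 4 |
| 6.00 | 72 | 1 |
| 8.00 | 68 | 4 |
| 12.0 | 67 | 4 |

(standard deviation of a reading: 2 percentage points)

1. share of isomer of the product in isomer of the product plus target at 2.5 min
2. share of isomer of the product in isomer of the product plus target at 40 min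
3. share of isomer of the product in isomer of the product plus target at 10 h



In birch, reagent was the smaller charge, and isomer plus target read 73.0 % at 6.00 h against the 73.3 % that the reagent charge allowed, so I took one reagent to go into each product. The flask reversed the order: starting material was the smaller charge, the limiting reagent. I therefore wrote the reagent balance, charge minus what starting material can take, and called the remainder spare reagent: 33.3 % of the reagent charge, the part still free once starting material is used up, which is [reagent] = 0.750 M.

So I expected you to find isomer plus target near 100 % of the starting material in the flask at 10 h. Add no reagent to it, since its charge already stood above what starting material can take. Do not take an early reading for the end either: in birch, target went from 15 % at 1.00 h to 4 % at 3.00 h while isomer rose.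

The forecast gave shares of 5 %, 60 % and 95 %, saying “I read target as the primary product, isomerising towards a plateau of about 95% isomer”.

The flask gave 4.15 %, 63.5 % and 95.2 %, each within the tolerance of the forecast.

    starting material + free catalyst ⇌ free catalyst + intermediate (K = 0.820, k = 0.266 M⁻¹ s⁻¹)
    reagent + second catalyst + intermediate → second catalyst + target (k = 0.158 M⁻² s⁻¹)
    target ⇌ isomer of the product (K = 20.0, k = 7.63 × 10⁻⁴ s⁻¹)

At 10.0 h the flask held reagent at 33 % of its charge and starting material at 0 %, beside my spare reagent of 33.3 %. The neighbouring flask held 3.00 mM of second catalyst, less than the 7.5 mM of the flask. Second catalyst stands nowhere in the balance, so I reckoned the same spare reagent, 33.3 %, for it. At 10.0 h the neighbouring flask held reagent at 33 % of its charge, with starting material at 0.073 % and a share of 95.2 %. Its share at 40 min was lower than in the flask, at 58.6 % against 63.5 %.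

The readings are simulated with made-up constants, noise included.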